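The south-west flask holds 25.0 mM of starting material over 0.250 mM of catalyst, and I count it by what I call the fraction left, one minus [target] over the charge.

| flask | starting material | catalyst | target | time |
|---|---|---|---|---|
| north | 50.0 mM | 0.500 mM |  |  |
| north-west | 30.0 mM | 0.500 mM |  |  |
| west | 150 mM | 0.500 mM |  |  |
| south | 50.0 mM | 0.500 mM | 25.0 mM |  |
| south-west | 25.0 mM | 0.250 mM |  | 7.7 min |

| run | time / min | [target] / mM |
|---|---|---|
| north run | 0.44 | 3.32 |
| north run | 1.3 | 10.00 |
| north run | 2.5 | 17.49 |
| north run | 4.0 | 25.46 |
| north run | 5.8 | 31.34 |
| north run | 7.7 | 34.50 |
| north-west run | 0.44 | 2.67 |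
| north-west run | 1.3 | 8.04 |
| north-west run | 2.5 | 13.70 |
| north-west run | 4.0 | 18.33 |
| north-west run | 5.8 | 21.81 |
| north-west run | 7.7 | 21.99 |
| west run | 0.44 | 5.39 |
| west run | 1.3 | 15.00 |
| west run | 2.5 | 27.76 |
| west run | 4.0 | 41.11 |
| west run | 5.8 | 55.23 |
| west run | 7.7 | 67.11 |
| south run | 0.44 | 27.90 |
| south run | 1.3 | 32.96 |
| south run | 2.5 | 39.17 |
| south run | 4.0 | 45.03 |
| south run | 5.8 | 49.07 |
| south run | 7.7 | 50.99 |

(scatter of a reading: 0.2 mM)

- the power of [starting material] that the first rate follows, about the charge of the north run; measure it at two percent of starting material made into target (one fixed amount of target, the same in the runs compared)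
- target in the south-west run at 7.7 min, as a share of the starting material charged

- Overall: starting material -> target, with catalyst as catalyst.
- Constant volume, constant temperature.
- What is held in complexes is read along with the free species.
- An order is taken over about fifteen percent of the charge, up and down.

I first try what the given numbers are worth. The scatter of 0.2 mM is 0.667 % of the north-west charge. At 4.0 min the fraction left is 38.9 % in the north-west run and 49.1 % in the north run, so the step in charge from 30.0 mM down to 25.0 mM is worth about 2.5 percentage points, more than the scatter. Time is worth more again: the north-west run loses 15 points of its fraction left between 2.5 min and 4.0 min.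

So the clock has to be right, and the north, north-west, west and south runs hold 0.500 mM of catalyst, which leaves proportionality to catalyst as my assumption. Then the measure of progress is the catalyst clock, catalyst charge times time, and the south-west run reaches 0.116 M·s. The north-west run reaches that clock at 3.85 min. Interpolating the logarithm of the fraction left between its readings at 2.5 min and 4.0 min gives 40.2 %, and the charge step brings my south-west figure to 37.7 % left, or 62.3 % made. The first readings of the north and north-west runs, taken at one time and not at one amount of target, give an order of 0.427.

The forecast, lower than my figure, gives 60 % (51 % to 68 %) and an order of 0.47 (0.33 to 0.62), saying “I assume rate is first order in catalyst”.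

The flask gives 58.1 % and an order of 0.41, so the south-west fraction left is 41.9 %.

    catalyst + starting material ⇌ catalyst-substrate complex, settled at all times (33.20 M⁻¹)
    catalyst-substrate complex ⇌ target + catalyst (51.90 min⁻¹, 43.26 M⁻¹ min⁻¹)
    target → decomposed product (0.04710 min⁻¹)
    2 starting material ⇌ idle substrate dimer, settled at all times (84.00 M⁻¹)

The decomposition step holds no catalyst: 0.0471 min⁻¹ times the 7.7 min of the south-west run is 0.363, against 0.181 over the 3.85 min of the same clock in the north-west run. On the clock again, the north run at 4.0 min stands at 0.120 M·s, and its fraction left there, higher than the south-west one, is 49.1 %.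

The runs are calculated from invented constants.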